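Ring C (the terminal 2,4-dihydroxy-6-methylbenzoyl group) has the oxygen pattern of a folded tetraketide. It is therefore cut across its C1–C6 bond to an open 3,5,7-trioxooctanoyl chain already esterified to O-4 of ring B. The ester to the doubly ortho-flanked carboxyl carbon is thus formed before ring C exists, from a phenol and an acylketene. In one operation chain C2 then adds to the C7 ketone, and loss of water with enolisation at C3 and C5 delivers the aromatic ring, which is the target. The precursor is methyl lecanorate, made by conventional depside chemistry, carrying the linear triketo ester on its only unchelated hydroxyl.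

Key step: step 8

Remarks on the chemistry (they apply to all steps below)
- Labels: ring A is the methyl benzoate ring, ring B the central ring, ring C the terminal ring; in each ring C1 carries the carbonyl carbon. Chain positions run from C1 (ester carbonyl) to C8 (methyl). Chain C2 becomes ring C1, chain C7 becomes ring C6.
- The ring closure is 6-(enolendo)-exo-trig: the enolate double bond C2=C3 lies inside the ring being formed. An enolexo label would fit only the ester-enolate canonical form.
- Precursor design: the hydroxyls at C2 of rings A and B stay free. Each is locked in a hydrogen bond to its ester carbonyl, so neither should compete for the acylketene, and no deprotection follows the key step.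
- The triketo ester 12 is drawn as the triketone but will be a keto–enol mixture. It is not purified, because aryl β-keto esters can revert to ketene and phenol on heating.
- No alkoxide, hydroxide or alcohol solvent is used after step 4, so the depside esters are not exposed to transesterification.
- Assumption: compounds 1, 4 and 8 are purchased. The target has no stereocentre.

Step 1
Reactants: 1 2,4-dihydroxy-6-methylbenzaldehyde
Product: 2 2,4-bis(benzyloxy)-6-methylbenzaldehyde
Conditions: BnBr (2.5 equiv), K2CO3, DMF, 60 °C
Reagents that add atoms: benzyl bromide BrCc1ccccc1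
Why: Williamson ether synthesis, in which carbonate deprotonates both phenols and the phenoxides displace bromide by SN2, warm DMF being enough to benzylate the hydroxyl that is chelated to the aldehyde.

Step 2
Reactants: 2 2,4-bis(benzyloxy)-6-methylbenzaldehyde
Product: 3 2,4-bis(benzyloxy)-6-methylbenzoic acid
Conditions: NaClO2, NaH2PO4, 2-methyl-2-butene, t-BuOH/THF/H2O, rt
Reagents that add atoms: sodium chlorite [Na+].[O-]Cl=O
Why: Pinnick oxidation, in which chlorous acid adds to the aldehyde and fragments to the acid under buffered conditions that spare benzyl ethers, while 2-methyl-2-butene removes hypochlorous acid before it can chlorinate the electron-rich ring.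

Step 3
Reactants: 3 2,4-bis(benzyloxy)-6-methylbenzoic acid; 4 methyl orsellinate
Product: 6 methyl 4-{[2,4-bis(benzyloxy)-6-methylbenzoyl]oxy}-2-hydroxy-6-methylbenzoate, via mixed trifluoroacetic anhydride 5 (not isolated)
Conditions: (CF3CO)2O, PhMe, 0 °C → rt
Reagents that add atoms: none
Why: Mixed-anhydride esterification (the classical trifluoroacetic anhydride depside coupling), in which the electron-rich aroyl group of 5 is transferred to the para hydroxyl of 4, the ortho hydroxyl being hydrogen-bonded to the ester carbonyl and therefore left alone.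

Step 4
Reactants: 6 methyl 4-{[2,4-bis(benzyloxy)-6-methylbenzoyl]oxy}-2-hydroxy-6-methylbenzoate
Product: 7 methyl lecanorate (methyl 4-[(2,4-dihydroxy-6-methylbenzoyl)oxy]-2-hydroxy-6-methylbenzoate)
Conditions: H2 (1 atm), 10% Pd/C, EtOAc, rt
Reagents that add atoms: none
Why: Catalytic hydrogenolysis should cleave both benzyl aryl ethers under neutral conditions that touch neither the aryl ester nor the methyl ester.

Step 5
Reactants: 8 2,2,6-trimethyl-4H-1,3-dioxin-4-one
Product: 9 2,2-dimethyl-6-(2-oxopropyl)-4H-1,3-dioxin-4-one
Conditions: LiN(SiMe3)2 (2 equiv), THF, −78 °C; AcCl; aq. NH4Cl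
Reagents that add atoms: acetyl chloride CC(Cl)=O
Why: Vinylogous deprotonation of the 6-methyl group gives the dienolate, which undergoes a crossed Claisen-type C-acylation at its terminal carbon, the second equivalent of base absorbing the more acidic product.

Step 6
Reactants: 9 2,2-dimethyl-6-(2-oxopropyl)-4H-1,3-dioxin-4-one
Product: 10 6-(2,4-dioxopentyl)-2,2-dimethyl-4H-1,3-dioxin-4-one
Conditions: LiN(iPr)2 (2.2 equiv), THF, −78 °C; ZnEt2; MeC(O)N(OMe)Me, −78 → −10 °C; aq. HCl to pH 3; used crude
Reagents that add atoms: N-methoxy-N-methylacetamide CON(C)C(C)=O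
Why: Acylation of a β-dicarbonyl dianion (crossed Claisen condensation), in which the second carbanion sits on the terminal methyl group, zinc tempers its basicity, and the chelated adduct of the Weinreb amide (Weinreb ketone synthesis) stops at the ketone.

Step 7
Reactants: 7 methyl lecanorate; 10 6-(2,4-dioxopentyl)-2,2-dimethyl-4H-1,3-dioxin-4-one
Product: 12 methyl 2-hydroxy-4-{[2-hydroxy-6-methyl-4-(3,5,7-trioxooctanoyloxy)benzoyl]oxy}-6-methylbenzoate, via acylketene 11 (not isolated)
Conditions: PhMe/1,4-dioxane (3:1), 105 °C, 10 (1.5 equiv) added over 30 min to concentrated 7, N2 sweep; concentrate below 30 °C; crude used at once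
Reagents that add atoms: none
Why: Thermal retro-hetero-Diels–Alder fragmentation of the dioxinone expels acetone and gives acylketene 11, to which a phenolic O–H adds (acylketene acylation, as in the preparation of aryl acetoacetates from dioxinones), and of the three hydroxyls of 7 only O-4 of ring B is free of a hydrogen bond to an ester carbonyl.

Step 8
Reactants: 12 methyl 2-hydroxy-4-{[2-hydroxy-6-methyl-4-(3,5,7-trioxooctanoyloxy)benzoyl]oxy}-6-methylbenzoate
Product: 14 target methyl 4-{[4-{[2,4-dihydroxy-6-methylbenzoyl]oxy}-2-hydroxy-6-methylbenzoyl]oxy}-2-hydroxy-6-methylbenzoate, via cyclic aldol 13 (not isolated)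
Conditions: Et3N (3 equiv), CH2Cl2, 0 °C → rt; then HCl (4 M in 1,4-dioxane), rt
Reagents that add atoms: none
Why: Triethylamine forms the enolate of the C1–C3 β-keto ester, whose carbon C2 adds to the C7 methyl ketone to give cyclic aldol 13; E1cB loss of water and tautomerisation of the C3 and C5 carbonyls then give the resorcinol ring irreversibly, the acid completing any dehydration that lags. The closest known reaction type is the base-mediated aldol cyclisation–aromatisation of 3,5,7-triketo esters to resorcylates, established for esters made by acylketene trapping. Ring C closes in a 6-(enolendo)-exo-trig mode, with enolate carbons C2 and C3 inside the new ring and the C7 carbonyl oxygen outside it. No stereocentre has to be controlled, since the two centres of 13 are erased on aromatisation. The selectivity needed is aldol closure (C2 to C7) over Claisen closure (C6 to C1 with loss of the ring B aryloxide), over lactonisation of the C5 enol oxygen onto C1, and over E1cB release of the aryloxide. What should secure it is the higher electrophilicity of ketone C7 compared with the enolised ester carbon C1, the doubly activated and most nucleophilic position C2, and a weak amine base in an aprotic solvent at low temperature, in which the aryloxide is poorly solvated as a leaving group.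

Compound list
1 | 2,4-dihydroxy-6-methylbenzaldehyde | Cc1cc(O)cc(O)c1C=O | starting material
2 | 2,4-bis(benzyloxy)-6-methylbenzaldehyde | Cc1cc(OCc2ccccc2)cc(OCc2ccccc2)c1C=O | intermediate
3 | 2,4-bis(benzyloxy)-6-methylbenzoic acid | Cc1cc(OCc2ccccc2)cc(OCc2ccccc2)c1C(=O)O | intermediate
4 | methyl orsellinate (methyl 2,4-dihydroxy-6-methylbenzoate) | COC(=O)c1c(C)cc(O)cc1O | starting material
5 | 2,4-bis(benzyloxy)-6-methylbenzoic trifluoroacetic anhydride | Cc1cc(OCc2ccccc2)cc(OCc2ccccc2)c1C(=O)OC(=O)C(F)(F)F | intermediate (not isolated)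
6 | methyl 4-{[2,4-bis(benzyloxy)-6-methylbenzoyl]oxy}-2-hydroxy-6-methylbenzoate | COC(=O)c1c(C)cc(OC(=O)c2c(C)cc(OCc3ccccc3)cc2OCc2ccccc2)cc1O | intermediate
7 | methyl lecanorate | COC(=O)c1c(C)cc(OC(=O)c2c(C)cc(O)cc2O)cc1O | intermediate
8 | 2,2,6-trimethyl-4H-1,3-dioxin-4-one | CC1=CC(=O)OC(C)(C)O1 | starting material
9 | 2,2-dimethyl-6-(2-oxopropyl)-4H-1,3-dioxin-4-one | CC(=O)CC1=CC(=O)OC(C)(C)O1 | intermediate
10 | 6-(2,4-dioxopentyl)-2,2-dimethyl-4H-1,3-dioxin-4-one | CC(=O)CC(=O)CC1=CC(=O)OC(C)(C)O1 | intermediate
11 | 3,5-dioxohexanoylketene (3,5,7-trioxooct-1-en-1-one) | CC(=O)CC(=O)CC(=O)C=C=O | intermediate (not isolated)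
12 | methyl 2-hydroxy-4-{[2-hydroxy-6-methyl-4-(3,5,7-trioxooctanoyloxy)benzoyl]oxy}-6-methylbenzoate (triketo ester on O-4 of ring B; keto–enol mixture) | COC(=O)c1c(C)cc(OC(=O)c2c(C)cc(OC(=O)CC(=O)CC(=O)CC(C)=O)cc2O)cc1O | intermediate
13 | methyl 2-hydroxy-4-{[2-hydroxy-4-({[2-hydroxy-2-methyl-4,6-dioxocyclohexyl]carbonyl}oxy)-6-methylbenzoyl]oxy}-6-methylbenzoate (cyclic aldol; its two transient stereocentres form without control and are lost) | COC(=O)c1c(C)cc(OC(=O)c2c(C)cc(OC(=O)C3C(=O)CC(=O)CC3(C)O)cc2O)cc1O | intermediate (not isolated)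
14 | methyl 4-{[4-{[2,4-dihydroxy-6-methylbenzoyl]oxy}-2-hydroxy-6-methylbenzoyl]oxy}-2-hydroxy-6-methylbenzoate (CNP0212402.0, achiral) | COC(=O)c1c(C)cc(OC(=O)c2c(C)cc(OC(=O)c3c(C)cc(O)cc3O)cc2O)cc1O | target

Total step count: 8
Longest linear sequence: 6 (steps 1, 2, 3, 4, 7, 8); steps 5 and 6 form the second branch, which joins at step 7.

Steps most likely to fail

1. Step 8. The chain may expel the ring B aryloxide instead of closing by aldol addition. The routes for this are Claisen attack of C6 on C1, lactonisation of the C5 enol oxygen onto C1, or base-induced reversion to the ketene; each returns methyl lecanorate. The aryl ester is a better leaving group than the alkyl esters on which this cyclisation is usually run. The fallback gives up the late ring formation and brings ring C in as a finished, protected acid. It sets out from 7 and uses acid 3. Coupling with (CF3CO)2O in PhMe at rt, through mixed anhydride 5, should acylate the unchelated O-4 of ring B and give methyl 4-{[4-{[2,4-bis(benzyloxy)-6-methylbenzoyl]oxy}-2-hydroxy-6-methylbenzoyl]oxy}-2-hydroxy-6-methylbenzoate F1. Hydrogenolysis (H2, 10% Pd/C, EtOAc) then returns to the route at 14.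

2. Step 7. The acylketene may be captured by its own C5 enol oxygen before the phenol adds, or the aryl ester may revert thermally to ketene and phenol. Incomplete dissolution of 7 or acylation at a chelated hydroxyl would also lower conversion. The fallback closes ring C on the dioxinone itself, where the ester oxygen is part of a ring and cannot leave, and then attaches it by classical esterification. It sets out from 10. Et3N in CH2Cl2 at rt should give 7-hydroxy-2,2,5-trimethyl-4H-1,3-benzodioxin-4-one F2 by the same aldol–aromatisation. BnBr and K2CO3 in DMF give 7-(benzyloxy)-2,2,5-trimethyl-4H-1,3-benzodioxin-4-one F3. KOH in aqueous DMSO at 80 °C, then acidification, opens the acetonide to 4-(benzyloxy)-2-hydroxy-6-methylbenzoic acid F4. (CF3CO)2O in PhMe converts it into 4-(benzyloxy)-2-hydroxy-6-methylbenzoic trifluoroacetic anhydride F5 (not isolated), which acylates O-4 of ring B of 7 to give methyl 4-{[4-{[4-(benzyloxy)-2-hydroxy-6-methylbenzoyl]oxy}-2-hydroxy-6-methylbenzoyl]oxy}-2-hydroxy-6-methylbenzoate F6. Hydrogenolysis (H2, 10% Pd/C, EtOAc) returns to the route at 14.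

3. Step 6. Dianion formation may be incomplete, the acylation may go to oxygen, or the sensitive diketo-dioxinone may condense with itself or aromatise during isolation. The fallback builds the same compound by C-acylation of a β-keto ester and decarboxylation, avoiding the dianion. It sets out from 8. LiN(SiMe3)2 in THF at −78 °C followed by allyl 3-chloro-3-oxopropanoate gives allyl 4-(2,2-dimethyl-4-oxo-4H-1,3-dioxin-6-yl)-3-oxobutanoate F7. MgCl2, pyridine and AcCl in CH2Cl2 at 0 °C give allyl 2-acetyl-4-(2,2-dimethyl-4-oxo-4H-1,3-dioxin-6-yl)-3-oxobutanoate F8 by magnesium-enolate C-acylation. Pd(PPh3)4 (catalytic) and morpholine in THF at rt then remove the allyl group and the carboxyl, and the sequence returns to the route at 10.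

Further compounds
F1 | step 8 | methyl 4-{[4-{[2,4-bis(benzyloxy)-6-methylbenzoyl]oxy}-2-hydroxy-6-methylbenzoyl]oxy}-2-hydroxy-6-methylbenzoate | COC(=O)c1c(C)cc(OC(=O)c2c(C)cc(OC(=O)c3c(C)cc(OCc4ccccc4)cc3OCc3ccccc3)cc2O)cc1O
F2 | step 7 | 7-hydroxy-2,2,5-trimethyl-4H-1,3-benzodioxin-4-one | Cc1cc(O)cc2OC(C)(C)OC(=O)c12
F3 | step 7 | 7-(benzyloxy)-2,2,5-trimethyl-4H-1,3-benzodioxin-4-one | Cc1cc(OCc3ccccc3)cc2OC(C)(C)OC(=O)c12
F4 | step 7 | 4-(benzyloxy)-2-hydroxy-6-methylbenzoic acid | Cc1cc(OCc2ccccc2)cc(O)c1C(=O)O
F5 | step 7 | 4-(benzyloxy)-2-hydroxy-6-methylbenzoic trifluoroacetic anhydride | Cc1cc(OCc2ccccc2)cc(O)c1C(=O)OC(=O)C(F)(F)F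
F6 | step 7 | methyl 4-{[4-{[4-(benzyloxy)-2-hydroxy-6-methylbenzoyl]oxy}-2-hydroxy-6-methylbenzoyl]oxy}-2-hydroxy-6-methylbenzoate | COC(=O)c1c(C)cc(OC(=O)c2c(C)cc(OC(=O)c3c(C)cc(OCc4ccccc4)cc3O)cc2O)cc1O
F7 | step 6 | allyl 4-(2,2-dimethyl-4-oxo-4H-1,3-dioxin-6-yl)-3-oxobutanoate | C=CCOC(=O)CC(=O)CC1=CC(=O)OC(C)(C)O1
F8 | step 6 | allyl 2-acetyl-4-(2,2-dimethyl-4-oxo-4H-1,3-dioxin-6-yl)-3-oxobutanoate | C=CCOC(=O)C(C(C)=O)C(=O)CC1=CC(=O)OC(C)(C)O1
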